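The runs were computed on assumed constants, noise included.

- A leftover opens this: in Thursday's flask at 20.0 min, target and substrate together leave 3.80% of the charge unaccounted, a figure carrying the scatter of two readings.

| setting | Thursday's | zeta | theta | epsilon | alpha |
|---|---|---|---|---|---|
| substrate | 0.10 M | 0.10 M | 0.20 M | 0.40 M | 0.80 M |
| reagent | 0.507 M | 0.507 M | 0.507 M | 0.507 M | 0.507 M |
| initiator | 15 mM | 9.8 mM | 9.8 mM | 9.8 mM | 9.8 mM |
| remark | run made earlier |  |  |  |  |
| time |  | 1.0 h | 1.0 h | 1.0 h | 1.0 h |

Thursday's run (percent of the substrate charged)

| time / min | target / % | substrate / % |
|---|---|---|
| 1.50 | 3.2 | 97.5 |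
| 4.00 | 7.6 | 93.1 |
| 10.0 | 15.7 | 82.8 |
| 20.0 | 26.6 | 69.6 |

(readings scatter by 0.3 percentage points)

- in percentages every species weighs as the substrate in it: one ended chains A or side product counts as two
- what was read earlier has a scatter of 0.3 percentage points, one standard deviation
- steps thought possible: 2 second chain carrier -> ended chains B; reagent + first chain carrier <-> target + second chain carrier; 2 first chain carrier -> ended chains A; first chain carrier -> ended carrier; initiator -> 2 initiating radical; substrate + initiating radical -> capped initiator + first chain carrier; 2 reagent -> homo dimer; substrate + second chain carrier -> released group + first chain carrier; substrate + target -> side product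
- "hardly changes" means that all values lie within two and a half points (for a concentration: within two and a half percent of the largest)
- no earlier run changes the charge of initiator; that part of a forecast is a guess

1. [target] at the end for zeta, theta, epsilon, alpha, in this order
2. the course of these numbers from the first flask to the last (falls all the way / hardly changes / falls, then rises / rises, then falls / rises all the way)

- You can read the flask as a chain. The initiator starts carriers, the first chain carrier takes reagent to target and becomes the second chain carrier, and that one takes substrate back to the first chain carrier.
- Substrate in Thursday's run falls roughly pseudo-first-order, so I write the making of target as a times c(substrate). From the reading at 10.0 min, using the mean substrate, a is 0.0172 min⁻¹.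
- If carriers end in pairs, a goes as the square root of the initiator charge. That is a guess, because no earlier run varies the charge, and it gives 0.0139 min⁻¹ for the new flasks.
- I charge the leftover to substrate + target → side product, which counts as two. With target growing about linearly, so that its mean is half its end value, this reads as a constant k of 0.0842 M⁻¹ min⁻¹.
- Both making and loss carry c(substrate), which cancels in their ratio, so the share of fresh target lost is c(target) over a/k. That a/k, the target concentration at which loss equals making, is the ceiling: 0.165 M.
- Now take both ends. For the dilute end, I put target at the charge times the converted fraction 0.565. This dilute-end estimate gives 0.0565 M for zeta, below the ceiling, and 0.452 M for alpha, above it.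
- Joining the ends by adding reciprocals, my row is 0.0421 M, 0.0671 M, 0.0953 M, 0.121 M, rising at every step.
- The forecast gives 0.047 M, 0.077 M, 0.114 M, 0.143 M, course rises all the way, holding that “The target then tends to a ceiling”, and its last point stands above mine.
- The flasks give 0.0399 M, 0.0579 M, 0.0718 M, 0.0656 M, course rises, then falls, turning at a substrate charge of 0.48 M.

    2 second chain carrier → ended chains B (k = 1.20 × 10⁷ M⁻¹ s⁻¹)
    reagent + first chain carrier ⇌ target + second chain carrier (K = 0.316, k = 22300 M⁻¹ min⁻¹)
    2 first chain carrier → ended chains A (k = 9.00 × 10⁶ M⁻¹ s⁻¹)
    first chain carrier → ended carrier (k = 208 min⁻¹)
    initiator → 2 initiating radical (k = 0.0203 min⁻¹)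
    substrate + initiating radical → capped initiator + first chain carrier (k = 2.61 × 10⁵ M⁻¹ min⁻¹)
    2 reagent → homo dimer (k = 0.00122 M⁻¹ min⁻¹)
    substrate + second chain carrier → released group + first chain carrier (k = 20900 M⁻¹ min⁻¹)
    substrate + target → side product (k = 0.0385 M⁻¹ min⁻¹)

- In alpha, side product holds 20.1% of the charge, more than the 8.20% in target. Put to use on the end values, the ceiling gives the share of fresh target being lost at that moment as 24.2% in zeta and 39.8% in alpha. Over the whole run, a different measure, target lost over target made, with each side product counted as two in the percentages, is 8.57% in zeta and 55.1% in alpha.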